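**Plan**
- Retrosynthetic cuts: first the C2–C3 bond (carbinol carbon to the allylic CH2 of the farnesyl chain), then the aryl–C1(=O) bond, then the C2–O bond of a helper ether.
- Forward order: helper ether on a Weinreb amide, then the aryl ketone, then the C15 chain joined by a catalytic asymmetric phase-transfer alkylation, then one acid step that removes all three O-protecting groups. No ring is formed.
- Enabling feature: C2 lies between the C1 ketone carbonyl (conjugated to the 2,4-dioxygenated benzene ring) and its own oxygen, so as a CH2 it gives a planar, prochiral, doubly activated enolate. Its partner C3 is a primary allylic carbon next to C4=C5, an SN2 electrophile that needs no metal.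
- Stereochemistry: C2 (R) is set in the key step by the chiral ammonium cation of the ion pair. The 4E,8E geometry is carried in unchanged from (2E,6E)-farnesyl bromide.
- Helper: a bis(4-methoxyphenyl)methyl ether on the C2 oxygen gives the steric wing the ion pair needs. It ionises like a trityl ether, so it leaves together with the two aryl MOM groups.

Key step: step 4

Assumption: the cinchonine-derived salt should give the (R)-ether, because pseudoenantiomeric cinchonidinium salts give (S)-configured products in this reaction class. The catalyst is made from cinchonine in two standard steps (N-benzylation, O-allylation) and is not counted.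

**Step 1**
Reactants: 1 bis(4-methoxyphenyl)methanol; 2 2-chloro-N-methoxy-N-methylacetamide
Product: 4 2-[bis(4-methoxyphenyl)methoxy]-N-methoxy-N-methylacetamide, via sodium bis(4-methoxyphenyl)methanolate 3 (not isolated)
Conditions: NaH (1.1 equiv), THF, 0 °C; then 2, n-Bu4NI (5 mol%), 0 °C → rt
Reagents that add atoms: none
Why: Williamson ether synthesis, in which alkoxide 3 displaces the carbonyl-activated primary chloride by SN2 faster than it attacks the amide carbonyl, so the acid-labile diarylmethyl ether is made without acid.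

**Step 2**
Reactants: 5 4-bromoresorcinol (4-bromobenzene-1,3-diol)
Product: 6 1-bromo-2,4-bis(methoxymethoxy)benzene
Conditions: MOMCl (2.5 equiv), i-Pr2NEt (3 equiv), CH2Cl2, 0 °C → rt
Reagents that add atoms: chloromethyl methyl ether (MOMCl), COCCl
Why: Standard O-alkylation of both phenols with the reactive chloromethyl ether under amine base gives MOM ethers that withstand aryllithium and hydroxide and are removed by mild acid.

**Step 3**
Reactants: 6 1-bromo-2,4-bis(methoxymethoxy)benzene; 4 2-[bis(4-methoxyphenyl)methoxy]-N-methoxy-N-methylacetamide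
Product: 9 1-[2,4-bis(methoxymethoxy)phenyl]-2-[bis(4-methoxyphenyl)methoxy]ethan-1-one, via [2,4-bis(methoxymethoxy)phenyl]lithium 7 (not isolated), via lithium N-methoxy-N-methyl hemiaminal alkoxide 8 (not isolated)
Conditions: n-BuLi (1.05 equiv), THF, −78 °C; then 4, −78 → −40 °C; aq. NH4Cl
Reagents that add atoms: none
Why: Bromine–lithium exchange (faster than ortho-lithiation at −78 °C) gives the chelation-stabilised aryllithium 7, which adds once to the Weinreb amide, and the chelated adduct 8 collapses to the ketone only on work-up (Weinreb ketone synthesis).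

**Step 4**
Reactants: 9 1-[2,4-bis(methoxymethoxy)phenyl]-2-[bis(4-methoxyphenyl)methoxy]ethan-1-one; 10 (2E,6E)-farnesyl bromide
Product: 12 (2R,4E,8E)-1-[2,4-bis(methoxymethoxy)phenyl]-2-[bis(4-methoxyphenyl)methoxy]-5,9,13-trimethyltetradeca-4,8,12-trien-1-one, via caesium Z-enolate of 9 11 (not isolated)
Conditions: O(9)-allyl-N-(2,3,4-trifluorobenzyl)cinchoninium bromide (10 mol%), CsOH·H2O (5 equiv), 10 (1.5 equiv), CH2Cl2/n-hexane 1:1, −35 °C, Ar
Reagents that add atoms: none
Why: Solid CsOH deprotonates the C2 methylene of 9 at the interface, and the Z-enolate 11 enters the organic phase as a tight ion pair with the chiral quaternary ammonium cation, where its carbon attacks C1 of bromide 10 in an SN2 displacement. The closest known reaction type is the asymmetric phase-transfer alkylation of O-diarylmethyl aryl glycolyl ketones and of glycine imine esters with allylic and benzylic bromides under cinchona-derived ammonium catalysis. No ring is closed. The new C2 stereocentre is set by catalyst control: the cinchoninium cation covers one enolate face, with the bulky diarylmethoxy wing and the ortho-MOM aryl ring fixing the enolate geometry and its seating, so the bromide should approach the open face that leads to (R). The step needs C- over O-alkylation (soft allylic bromide, ion pair in a non-polar medium), attack at the primary C1 and not the fully substituted C3 of the allyl unit (no allyl-metal or cation, so the 2E,6E geometry is kept), and single alkylation without racemisation (the remaining C2–H of 12 is shielded and much harder to remove at −35 °C).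

**Step 5**
Reactants: 12 (2R,4E,8E)-1-[2,4-bis(methoxymethoxy)phenyl]-2-[bis(4-methoxyphenyl)methoxy]-5,9,13-trimethyltetradeca-4,8,12-trien-1-one
Product: 15 (2R,4E,8E)-1-(2,4-dihydroxyphenyl)-2-hydroxy-5,9,13-trimethyltetradeca-4,8,12-trien-1-one, via C2-hydroxy bis-MOM ketone 13 (not isolated), via 4-mono-MOM ketone 14 (not isolated)
Conditions: HCl (0.3 M) in MeOH/THF 3:1, 0 °C → rt
Reagents that add atoms: none
Why: Acid-catalysed solvolysis, in which the diarylmethyl ether ionises like a trityl ether to a doubly anisyl-stabilised cation that methanol captures, and the two MOM acetals then exchange to dimethoxymethane (the ortho one first, assisted by the ketone); dilute acid at or below room temperature should leave the trisubstituted alkenes and the C2 centre untouched.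

**Compound list**
1 | bis(4-methoxyphenyl)methanol | COc1ccc(C(O)c2ccc(OC)cc2)cc1 | starting material
2 | 2-chloro-N-methoxy-N-methylacetamide | CON(C)C(=O)CCl | starting material
3 | sodium bis(4-methoxyphenyl)methanolate | [Na+].[O-]C(c1ccc(OC)cc1)c1ccc(OC)cc1 | intermediate
4 | 2-[bis(4-methoxyphenyl)methoxy]-N-methoxy-N-methylacetamide | CON(C)C(=O)COC(c1ccc(OC)cc1)c1ccc(OC)cc1 | intermediate
5 | 4-bromoresorcinol | Oc1ccc(Br)c(O)c1 | starting material
6 | 1-bromo-2,4-bis(methoxymethoxy)benzene | COCOc1ccc(Br)c(OCOC)c1 | intermediate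
7 | [2,4-bis(methoxymethoxy)phenyl]lithium | [Li]c1ccc(OCOC)cc1OCOC | intermediate
8 | lithium 1-[2,4-bis(methoxymethoxy)phenyl]-2-[bis(4-methoxyphenyl)methoxy]-1-[methoxy(methyl)amino]ethan-1-olate | [Li+].[O-]C(COC(c1ccc(OC)cc1)c1ccc(OC)cc1)(N(C)OC)c1ccc(OCOC)cc1OCOC | intermediate
9 | 1-[2,4-bis(methoxymethoxy)phenyl]-2-[bis(4-methoxyphenyl)methoxy]ethan-1-one | COCOc1ccc(C(=O)COC(c2ccc(OC)cc2)c2ccc(OC)cc2)c(OCOC)c1 | intermediate
10 | (2E,6E)-farnesyl bromide, (2E,6E)-1-bromo-3,7,11-trimethyldodeca-2,6,10-triene | CC(C)=CCC/C(C)=C/CC/C(C)=C/CBr | starting material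
11 | caesium (Z)-1-[2,4-bis(methoxymethoxy)phenyl]-2-[bis(4-methoxyphenyl)methoxy]ethen-1-olate | [Cs+].[O-]/C(=C\OC(c1ccc(OC)cc1)c1ccc(OC)cc1)c1ccc(OCOC)cc1OCOC | intermediate
12 | (2R,4E,8E)-1-[2,4-bis(methoxymethoxy)phenyl]-2-[bis(4-methoxyphenyl)methoxy]-5,9,13-trimethyltetradeca-4,8,12-trien-1-one | CC(C)=CCC/C(C)=C/CC/C(C)=C/C[C@@H](OC(c1ccc(OC)cc1)c1ccc(OC)cc1)C(=O)c1ccc(OCOC)cc1OCOC | intermediate
13 | (2R,4E,8E)-1-[2,4-bis(methoxymethoxy)phenyl]-2-hydroxy-5,9,13-trimethyltetradeca-4,8,12-trien-1-one | CC(C)=CCC/C(C)=C/CC/C(C)=C/C[C@@H](O)C(=O)c1ccc(OCOC)cc1OCOC | intermediate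
14 | (2R,4E,8E)-2-hydroxy-1-[2-hydroxy-4-(methoxymethoxy)phenyl]-5,9,13-trimethyltetradeca-4,8,12-trien-1-one | CC(C)=CCC/C(C)=C/CC/C(C)=C/C[C@@H](O)C(=O)c1ccc(OCOC)cc1O | intermediate
15 | (2R,4E,8E)-1-(2,4-dihydroxyphenyl)-2-hydroxy-5,9,13-trimethyltetradeca-4,8,12-trien-1-one | CC(C)=CCC/C(C)=C/CC/C(C)=C/C[C@@H](O)C(=O)c1ccc(O)cc1O | target

**Count**
Total steps: 5. Longest linear sequence: 4 steps (1 → 3 → 4 → 5, or 2 → 3 → 4 → 5).

**Steps most likely to fail**

Step 4. The ion pair may discriminate the enolate faces poorly, or O-alkylation and base-mediated epimerisation of the product may compete. The fallback replaces catalyst control by auxiliary control and changes the order in which the fragments are joined. It sets out from 1 and 10 and comes back at 12. Alcohol 1 is O-alkylated with bromoacetic acid (NaH, 2.2 equiv, THF) to give 2-[bis(4-methoxyphenyl)methoxy]acetic acid F1. Pivaloyl chloride and Et3N convert this into the mixed pivalic anhydride F2, which acylates lithiated (S)-4-benzyloxazolidin-2-one to give the glycolyl imide (S)-4-benzyl-3-{2-[bis(4-methoxyphenyl)methoxy]acetyl}oxazolidin-2-one F3. Deprotonation with NaHMDS (THF, −78 °C) and alkylation with 10 on the face away from the benzyl group should give the (2R)-alkylated imide F4, whose minor diastereomer can be removed by chromatography. Me(MeO)NH·HCl/AlMe3 then gives the (2R)-Weinreb amide F5, and addition of aryllithium 7 (from 6) returns to 12.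

Step 5. The acid may add methanol or HCl to the trisubstituted alkenes, may drive attack of the C2 hydroxyl on the protonated C4=C5 bond, or may erode the C2 configuration by enolisation. The fallback replaces the single protic acidolysis by two orthogonal aprotic events. It sets out from 12 and comes back at 15. DDQ in CH2Cl2/pH 7 buffer at 0 °C removes the diarylmethyl ether by hydride abstraction and gives 13, which is isolated this time. ZnBr2/n-PrSH in CH2Cl2 at 0 °C then transfers both MOM groups to the thiol within minutes, without a Brønsted acid or protic medium, and gives 15.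

Step 3. The basic, chelated aryllithium may deprotonate the α-alkoxy amide instead of adding to it, which returns the amide and the protonated arene. The fallback uses a more electrophilic carbonyl and adjusts the oxidation level afterwards. It sets out from 4 and comes back at 9. DIBAL-H (THF, −78 °C) reduces 4 to 2-[bis(4-methoxyphenyl)methoxy]acetaldehyde F6. Aryllithium 7 adds to it at −78 °C to give the carbinol 1-[2,4-bis(methoxymethoxy)phenyl]-2-[bis(4-methoxyphenyl)methoxy]ethan-1-ol F7. Dess–Martin periodinane buffered with NaHCO3 oxidises the benzylic alcohol to 9.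

**Further compounds**
F1 | step 4 | 2-[bis(4-methoxyphenyl)methoxy]acetic acid | OC(=O)COC(c1ccc(OC)cc1)c1ccc(OC)cc1
F2 | step 4 | 2-[bis(4-methoxyphenyl)methoxy]acetic pivalic anhydride | CC(C)(C)C(=O)OC(=O)COC(c1ccc(OC)cc1)c1ccc(OC)cc1
F3 | step 4 | (S)-4-benzyl-3-{2-[bis(4-methoxyphenyl)methoxy]acetyl}oxazolidin-2-one | O=C(COC(c1ccc(OC)cc1)c1ccc(OC)cc1)N1[C@@H](Cc2ccccc2)COC1=O
F4 | step 4 | (S)-4-benzyl-3-[(2R,4E,8E)-2-[bis(4-methoxyphenyl)methoxy]-5,9,13-trimethyltetradeca-4,8,12-trienoyl]oxazolidin-2-one | CC(C)=CCC/C(C)=C/CC/C(C)=C/C[C@@H](OC(c1ccc(OC)cc1)c1ccc(OC)cc1)C(=O)N1[C@@H](Cc2ccccc2)COC1=O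
F5 | step 4 | (2R,4E,8E)-2-[bis(4-methoxyphenyl)methoxy]-N-methoxy-N,5,9,13-tetramethyltetradeca-4,8,12-trienamide | CC(C)=CCC/C(C)=C/CC/C(C)=C/C[C@@H](OC(c1ccc(OC)cc1)c1ccc(OC)cc1)C(=O)N(C)OC
F0 | step 5 | none | none
F6 | step 3 | 2-[bis(4-methoxyphenyl)methoxy]acetaldehyde | O=CCOC(c1ccc(OC)cc1)c1ccc(OC)cc1
F7 | step 3 | 1-[2,4-bis(methoxymethoxy)phenyl]-2-[bis(4-methoxyphenyl)methoxy]ethan-1-ol | OC(COC(c1ccc(OC)cc1)c1ccc(OC)cc1)c1ccc(OCOC)cc1OCOC
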